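Remark on numbering (assumption): the ring carbons are C1 (gem-dimethyl carbon), C2, C3 (oxygen-bearing), C4, C5 (methyl-bearing epoxide carbon) and C6 (epoxide carbon carrying the side chain); the side chain is C7=C8–C9(=O)–C10. In this numbering the target is (3S,5R,6S).

## Structural features

The target is a cyclohexane (C1–C6) cis-fused to an oxirane across C5–C6, that is, a 7-oxabicyclo[4.1.0]heptane. C1 carries two methyl groups, C5 one methyl group, C6 the (E)-3-oxobut-1-enyl chain C7–C10, and C3 an oxygen esterified with tetradecanoic (myristic) acid. There are three stereocentres: C5 (R) and C6 (S) are adjacent, fully substituted epoxide carbons, and C3 (S) stands 1,3 to C5 and 1,4 to C6. The epoxide oxygen is anti to the C3 oxygen, whereas the C6–C7 bond is cis to it. C1, C6 and C5 form a run of three contiguous fully substituted carbons, so the C1–C6 bond is the most congested bond of the skeleton. The fragile groups are the tetrasubstituted epoxide next to the enone (opened or rearranged by acid), the enone itself (a base-sensitive Michael acceptor) and the fatty ester (cleaved by hydride, alkoxide and fluoride), which therefore has to be introduced last. The real difficulty is twofold: to build the crowded ring with C3 in one absolute configuration, and to place the epoxide on the face opposite to a remote oxygen, which a hydroxyl-directed epoxidation cannot do. The key step exploits the cis-1,4 relationship of the C3–O and C6–C7 bonds across the six-membered ring, with C1 lying between C6 and the C2 methylene. With C7 as a carbonyl carbon, an O–C(=O) unit bridges C3 and C6, and the ring becomes the 2-oxabicyclo[2.2.2]octenone of a 2-pyrone/alkene Diels–Alder adduct in which C1 and C2 come from isobutylene.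

## Logic of the disconnections

18 ⇒ 16 + 17. The acyl C–O bond at O3 is cut first. The long-chain ester would not survive the hydride, alkoxide and fluoride steps, and its removal leaves the small polar core 16. The forward acylation must be mild and non-acidic, so that the epoxide and enone stay intact; the C3–O bond is not broken, so C3 keeps its configuration.

16 ⇒ 15. The O3–H is masked as a silyl ether (O–Si bond). The mask is needed from 11 onward so that O3 does not compete with the C7 hydroxyl for the aluminium, titanium and ruthenium reagents. The forward cleavage needs buffered fluoride.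

15 ⇒ 14. The C7=C8 double bond is cut, which removes C8–C10 as a three-carbon ylide and leaves an aldehyde without α-hydrogen. The forward olefination must be (E)-selective and must cope with the neopentyl-type hindrance at C6.

14 ⇒ 13. C7 is taken down to the alcohol level; no skeletal bond is cut. Only the primary allylic alcohol permits a reagent-controlled epoxidation. The forward oxidation must be neutral.

13 ⇒ 12. Both C–O bonds of the oxirane (C5–O and C6–O) are cut, giving the tetrasubstituted C5=C6 alkene with its C7 hydroxymethyl handle. Two stereocentres are removed at once. The forward step must deliver oxygen anti to the remote O3 substituent, so the face selection has to come from the chiral reagent and not from the substrate.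

12 ⇒ 11. C7 is raised to the ester level (C7–H bonds exchanged for C7–O bonds). This connects the allylic alcohol to a conjugated ester that can be reached by isomerisation. The forward reduction must be a clean 1,2-reduction of a hindered ester.

11 ⇒ 10. The O3–Si bond is cut. Silylation is placed after the isomerisation so that no silyloxy leaving group is present while a dienolate is formed.

10 ⇒ 9. The C5=C6 double bond is moved back to C4=C5 (exchange of the C4–H and C6–H bonds). This exposes C6 as a carbon with an acidic hydrogen, that is, as a former malonate carbon. The forward step must be a thermodynamic conjugation under base that does not expel the C3 oxygen.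

9 ⇒ 8. A second methoxycarbonyl group is placed on C6 (C6–C bond). C6 becomes the central carbon of a 1,3-diester, the pattern left by a pyrone-3-carboxylate. The forward step must remove one of two identical ester groups at a quaternary carbon.

8 ⇒ 7. O3 is joined to the carbonyl carbon of the ester cis to it (O–C(=O) bond, with loss of methanol). This reveals the bridged bicyclic lactone. The forward step is a simple alcoholysis that does not touch C3.

7 ⇒ 5 + 6. The C2–C3 and C1–C6 bonds are cut in a retro-[4+2] sense. This is the largest simplification of the route: the carbocycle, the congested C1–C6 bond, the quaternary C6 and the C3 stereocentre all go back to a flat, achiral diene and a four-carbon feedstock alkene. The forward step demands regiocontrol (CH2 of 6 to the oxygen-bearing diene terminus), control of the diene face by a chiral Lewis acid, and avoidance of CO2 loss from 7. The ester of 5 is kept as the methyl ester because it is at once the chelating group, the LUMO-lowering group and the future C7.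

5 ⇒ 3 (through 4). The ring O–C(=O) bond of 5 is cut and the enol oxygen is returned to a masked aldehyde. The forward step needs acetal hydrolysis, enolisation toward the alkylidene malonate, and lactonisation onto the ester that is necessarily cis.

3 ⇒ 1 + 2. The C=C bond between the future C6 and the future C5 is cut, which leads to two commercial compounds. The forward step is a condensation of a ketone with a malonate, which needs Lewis-acid activation, and the acetal has to survive it.

## Other disconnections considered

Alternative 1: The C4–C5 bond is cut, which opens the ring to the achiral trione 4,4-dimethylheptane-2,3,6-trione A2. In the forward direction a chiral secondary amine would convert the methyl ketone (future C3/C4) into its enamine. The enamine carbon C4 would add to the acetyl carbonyl of the 1,2-dione (future C5) in an intramolecular aldol reaction and give (R)-2-hydroxy-2,6,6-trimethylcyclohexane-1,4-dione A1.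
- In its favour: enamine aldol catalysis is mechanistically well understood, the precursor is achiral, and the tertiary C5–O centre is set catalytically.
- Against it here: A1 holds only one of the three stereocentres, and C3 and C6 are carbonyl groups. C3 would need a 1,3-controlled reduction. C7 would have to be added to the most hindered ketone, flanked by C1 and C5. The C5 oxygen would have to become the epoxide oxygen by displacement at the tertiary, neopentyl-like C6, for which no reliable stereospecific step is evident. The enamine could also attack the other carbonyl of the dione and close a five-membered ring.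
- Comparison: on mechanism the alternative is the better of the two, because its key step is established chemistry and the cycloaddition leading to 7 is not. On structure the chosen step is stronger, since 7 already holds C7, the C1–C6 bond and C3 in its final configuration. On step economy no saving is expected, because A2 needs its own assembly and more stereochemical operations follow the key step.

Alternative 2: The C5–C6 and C6–O bonds are cut together, which leads back to the acyclic chloro ester tert-butyl (5S)-5-[(tert-butyldimethylsilyl)oxy]-2-chloro-3,3-dimethyl-7-oxooctanoate A4. In the forward direction a strong hindered base would form the ester enolate at the chlorine-bearing carbon (future C6), which adds to the tethered methyl ketone (future C5) and closes the cyclohexane. The C5 alkoxide then displaces chloride at C6 (intramolecular Darzens reaction) and gives tert-butyl (1S,4S,6R)-4-[(tert-butyldimethylsilyl)oxy]-2,2,6-trimethyl-7-oxabicyclo[4.1.0]heptane-1-carboxylate A3.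
- In its favour: the carbocycle and the oxirane are made in one operation, and C7 arrives at the ester level directly on the epoxide. Neither a double-bond isomerisation nor a separate epoxidation is needed, so after the key step this plan is shorter than the chosen one; on this point it is the better.
- Against it here: the new C5–C6 bond joins two carbons that both become fully substituted, next to the quaternary C1. The methyl ketone is enolisable and carries the C3 silyloxy group in the β-position, so enolisation and β-elimination would compete with the aldol step. The configuration of C5/C6 relative to C3 would rest on 1,3-induction in the cyclisation and on a trans-diaxial chlorohydrin, neither of which is secured. A4, with its C3 stereocentre, needs its own linear asymmetric synthesis.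
- Comparison: on mechanism the Darzens reaction is classical and better precedented, but a lower stereocontrol is to be expected. On structure it sets C5 and C6 but presupposes C3, whereas the chosen step creates C3 and the ring from flat, achiral components. On step economy the totals should be similar, because the saving after the key step is spent on making A4.

Alternative 3: The C3–C4 bond is cut and C3 is reconnected to C6, which contracts the ring to the racemic vinylcyclobutanone 2-{[(tert-butyldimethylsilyl)oxy]methyl}-3,3-dimethyl-2-(prop-1-en-2-yl)cyclobutan-1-one A6. In the forward direction, on heating or irradiation, the acyl carbon C3 would migrate from C6 to the terminal carbon of the isopropenyl group (C4) in a 1,3-acyl shift. This releases the strain of the four-membered ring and gives 4-{[(tert-butyldimethylsilyl)oxy]methyl}-3,5,5-trimethylcyclohex-3-en-1-one A5.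
- In its favour: the tetrasubstituted C5=C6 alkene and C7 at the alcohol level are obtained directly, so the decarboxylation and isomerisation steps of the chosen plan would be unnecessary; on this structural point the alternative is the better. A6 could in principle come from a ketene [2+2] addition to 6, the same feedstock.
- Against it here: A5 is achiral. C3 would have to be created by enantioselective reduction of a ketone whose two α-methylene groups differ only at the β-position, a weak basis for reagent control. The β,γ-unsaturated ketone can slip into conjugation under acid or base. The acyl shift competes with cycloreversion and decarbonylation, and the densely substituted ketene needed for A6 is not trivial.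
- Comparison: on mechanism the acyl shift is a known reaction type and the chosen cycloaddition is not, a point for the alternative. On structure the chosen step is the only one of the four that sets C3 in its final configuration while the ring is formed. On step economy the plans are about equal once the asymmetric reduction and the synthesis of A6 are counted.

Key step: step 3

## Route

Step 1
Reactants: 1 4,4-dimethoxybutan-2-one; 2 dimethyl malonate
Product: 3 dimethyl 2-(4,4-dimethoxybutan-2-ylidene)malonate
Conditions: TiCl4 (2.0 equiv), pyridine (4.0 equiv), THF, 0 °C to rt
Reagents that add atoms: none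
Why: Knoevenagel condensation in its TiCl4–pyridine variant, the standard way to condense a ketone with a malonate: TiCl4 activates the ketone and templates the malonate enolate, and pyridine takes up HCl. The two ester groups are identical, so no alkene geometry arises; the acetal should survive the amine-buffered medium, and any partial loss of methanol to the enol ether is harmless because both forms converge on 5 in step 2.

Step 2
Reactants: 3 dimethyl 2-(4,4-dimethoxybutan-2-ylidene)malonate
Product: 5 methyl 4-methyl-2-oxo-2H-pyran-3-carboxylate, via dimethyl 2-(4-oxobutan-2-ylidene)malonate 4 (not isolated)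
Conditions: HCO2H–H2O (9:1), 90 °C
Reagents that add atoms: water, O
Why: Acid hydrolysis of the acetal gives aldehyde 4, whose extended enol (conjugated with the alkylidene malonate) attacks the ester that is necessarily cis to it and expels methanol (lactonisation by acyl substitution). The driving force is the formation of the conjugated 2-pyranone.

Step 3
Reactants: 5 methyl 4-methyl-2-oxo-2H-pyran-3-carboxylate; 6 2-methylprop-1-ene (isobutylene)
Product: 7 methyl (1S,4R)-5,8,8-trimethyl-3-oxo-2-oxabicyclo[2.2.2]oct-5-ene-4-carboxylate
Conditions: Cu(OTf)2 (10 mol %), (S,S)-tBu-box (11 mol %), 2,6-di-tert-butylpyridine (10 mol %), 4 Å MS, 6 (10 equiv), CH2Cl2, sealed vessel, 0 °C to rt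
Reagents that add atoms: none
Why: Proposed new method: Cu(OTf)2 carrying the C2-symmetric ligand (S,S)-tBu-box, 2,2'-(propane-2,2-diyl)bis[(4S)-4-tert-butyl-4,5-dihydro-1,3-oxazole], should chelate the lactone and ester carbonyl oxygens of 5 as a 1,3-dicarbonyl and lower the LUMO of its diene, so that the electron-rich alkene 6 can add in an inverse-electron-demand Diels–Alder reaction; the closest known reaction types are the bis(oxazoline)–Cu(OTf)2-catalysed [4+2] addition of enol ethers to 3-alkoxycarbonyl-2-pyrones and the high-pressure addition of unactivated alkenes to 2-pyrones. The CH2 terminus of 6 should bond first to the pyrone carbon that bears the ring oxygen (target C3), and the developing tertiary cation should be captured by the metal-bound malonate-type carbon (target C6), a concerted but strongly asynchronous [4πs+2πs] process. The carbocycle C1–C6 is closed intermolecularly by these two bonds (C2–C3 and C1–C6) in one suprafacial event, and the bridged six-membered lactone ring arises at the same moment without a separate lactonisation, because the O–C(=O) unit of the pyrone becomes the two-atom bridge across C3 and C6. Regioselectivity follows from the matching polarisation of the partners (the largest LUMO coefficient at the oxygen-bearing diene terminus, Markovnikov charge development in 6), and no endo/exo question exists because the substituted carbon of 6 carries two identical groups. The relative configuration of the two new stereocentres (the bridgeheads, target C3 and C6) is fixed by the geometry of the bridge, and their absolute configuration by the catalyst: in the square-planar chelate the tert-butyl group next to the lactone carbonyl shields one face of the pyrone, and attack on the open face is expected to lead to (1S,4R)-7, that is, to target C3 in its final configuration, the (R,R)-ligand being used instead should the sense of induction prove opposite. Proton loss from the cationic terminus (ene-type addition), cationic oligomerisation of 6 and CO2 extrusion from 7 are to be suppressed by the hindered pyridine as a proton trap, the molecular sieves, the excess of 6 and a temperature not above room temperature.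

Step 4
Reactants: 7 methyl (1S,4R)-5,8,8-trimethyl-3-oxo-2-oxabicyclo[2.2.2]oct-5-ene-4-carboxylate
Product: 8 dimethyl (4S)-4-hydroxy-2,6,6-trimethylcyclohex-2-ene-1,1-dicarboxylate
Conditions: NaOMe (0.2 equiv), MeOH, 0 °C
Reagents that add atoms: methanol, CO
Why: Base-catalysed methanolysis (transesterification) of the strained bridged lactone; attack of methoxide at either carbonyl group leads to the same geminal dimethyl diester. The C3–O bond is not broken, so C3 keeps its configuration, and C6 ceases to be a stereocentre.

Step 5
Reactants: 8 dimethyl (4S)-4-hydroxy-2,6,6-trimethylcyclohex-2-ene-1,1-dicarboxylate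
Product: 9 methyl (4S)-4-hydroxy-2,6,6-trimethylcyclohex-2-ene-1-carboxylate (mixture of C1 epimers)
Conditions: LiCl (3 equiv), H2O (2 equiv), DMSO, 150 °C
Reagents that add atoms: none
Why: Krapcho dealkoxycarbonylation: chloride demethylates one ester by SN2 attack at the O-methyl group, the carboxylate loses CO2, and the allyl-stabilised ester enolate is protonated by water, kinetically at C6. The quaternary centre does not hinder the reaction because the attack takes place at the remote methyl group, and the C6 epimers converge in step 6.

Step 6
Reactants: 9 methyl (4S)-4-hydroxy-2,6,6-trimethylcyclohex-2-ene-1-carboxylate (mixture of C1 epimers)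
Product: 10 methyl (4R)-4-hydroxy-2,6,6-trimethylcyclohex-1-ene-1-carboxylate
Conditions: NaOMe (2 equiv), MeOH, 65 °C
Reagents that add atoms: none
Why: Base-mediated conjugation of a β,γ-unsaturated ester to the tetrasubstituted α,β-unsaturated ester through the dienolate (deprotonation at C6, reprotonation at C4); methoxide in methanol makes ester exchange degenerate and reopens any lactone. The step is run on the free alcohol, because hydroxide or alkoxide is a far poorer leaving group from the dienolate than a silyloxy group, so vinylogous β-elimination of the C3 oxygen should not compete. C3 is remote from the acidic positions and is not epimerised; its descriptor changes from S to R only because the ligand priorities change.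

Step 7
Reactants: 10 methyl (4R)-4-hydroxy-2,6,6-trimethylcyclohex-1-ene-1-carboxylate
Product: 11 methyl (4R)-4-[(tert-butyldimethylsilyl)oxy]-2,6,6-trimethylcyclohex-1-ene-1-carboxylate
Conditions: TBSCl, imidazole, DMF, rt
Reagents that add atoms: tert-butyldimethylsilyl chloride (TBSCl), CC(C)(C)[Si](C)(C)Cl
Why: Imidazole-promoted silylation of an unhindered secondary alcohol; the O–Si bond is formed without touching the C3–O bond, so the configuration is retained.

Step 8
Reactants: 11 methyl (4R)-4-[(tert-butyldimethylsilyl)oxy]-2,6,6-trimethylcyclohex-1-ene-1-carboxylate
Product: 12 [(4R)-4-[(tert-butyldimethylsilyl)oxy]-2,6,6-trimethylcyclohex-1-en-1-yl]methanol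
Conditions: iBu2AlH (2.5 equiv), CH2Cl2, −78 to 0 °C; aqueous potassium sodium tartrate work-up
Reagents that add atoms: none
Why: iBu2AlH reduces the hindered conjugated ester by two 1,2-hydride transfers to the primary allylic alcohol; the silyl ether and the tetrasubstituted alkene are inert to the reagent.

Step 9
Reactants: 12 [(4R)-4-[(tert-butyldimethylsilyl)oxy]-2,6,6-trimethylcyclohex-1-en-1-yl]methanol
Product: 13 [(1R,4S,6R)-4-[(tert-butyldimethylsilyl)oxy]-2,2,6-trimethyl-7-oxabicyclo[4.1.0]heptan-1-yl]methanol
Conditions: Ti(OiPr)4 (1.0 equiv), D-(−)-diethyl tartrate (1.2 equiv), tBuOOH (2 equiv, anhydrous in decane), 4 Å MS, CH2Cl2, −20 °C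
Reagents that add atoms: tert-butyl hydroperoxide, CC(C)(C)OO
Why: Katsuki–Sharpless asymmetric epoxidation: the C7 alkoxide and the peroxide are bound to the same titanium–tartrate centre, and with D-(−)-diethyl tartrate the oxygen is delivered to the alkene face on which the sequence CH2OH → C5 → C1 around C6 runs counter-clockwise, which is the face anti to the C3 silyloxy group. C5 and C6 are thus set together under reagent control (the remote C3 centre should exert little bias), and a full equivalent of the titanium–tartrate complex is used because the alkene is tetrasubstituted and flanked by the gem-dimethyl group.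

Step 10
Reactants: 13 [(1R,4S,6R)-4-[(tert-butyldimethylsilyl)oxy]-2,2,6-trimethyl-7-oxabicyclo[4.1.0]heptan-1-yl]methanol
Product: 14 (1S,4S,6R)-4-[(tert-butyldimethylsilyl)oxy]-2,2,6-trimethyl-7-oxabicyclo[4.1.0]heptane-1-carbaldehyde
Conditions: nPr4N[RuO4] (5 mol %), NMO (1.5 equiv), 4 Å MS, CH2Cl2, rt
Reagents that add atoms: none
Why: Ley–Griffith oxidation of the primary alcohol to the aldehyde under neutral conditions that leave the epoxide and the silyl ether intact. The aldehyde has no α-hydrogen, so it cannot epimerise, and the sieves prevent hydrate formation and over-oxidation.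

Step 11
Reactants: 14 (1S,4S,6R)-4-[(tert-butyldimethylsilyl)oxy]-2,2,6-trimethyl-7-oxabicyclo[4.1.0]heptane-1-carbaldehyde
Product: 15 (3E)-4-[(1S,4S,6R)-4-[(tert-butyldimethylsilyl)oxy]-2,2,6-trimethyl-7-oxabicyclo[4.1.0]heptan-1-yl]but-3-en-2-one
Conditions: Ph3P=CHC(O)CH3 (2 equiv), toluene, 90 °C
Reagents that add atoms: 1-(triphenylphosphoranylidene)propan-2-one (acetonylidene triphenylphosphorane), CC(=O)C=P(c1ccccc1)(c1ccccc1)c1ccccc1
Why: Wittig olefination with a ketone-stabilised ylide, which should give the (E)-enone through the reversibly formed oxaphosphetane. The conditions are neutral and salt-free, the aldehyde cannot enolise, and heating compensates for the neopentyl-type hindrance at C6.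

Step 12
Reactants: 15 (3E)-4-[(1S,4S,6R)-4-[(tert-butyldimethylsilyl)oxy]-2,2,6-trimethyl-7-oxabicyclo[4.1.0]heptan-1-yl]but-3-en-2-one
Product: 16 (3E)-4-[(1S,4S,6R)-4-hydroxy-2,2,6-trimethyl-7-oxabicyclo[4.1.0]heptan-1-yl]but-3-en-2-one
Conditions: nBu4NF (1.5 equiv), AcOH (1.5 equiv), THF, 0 °C to rt
Reagents that add atoms: none
Why: Fluoride-induced cleavage of the Si–O bond, driven by the strong Si–F bond. Buffering with acetic acid keeps the medium close to neutral, so that neither the enone (base) nor the epoxide (strong acid) is attacked.

Step 13
Reactants: 16 (3E)-4-[(1S,4S,6R)-4-hydroxy-2,2,6-trimethyl-7-oxabicyclo[4.1.0]heptan-1-yl]but-3-en-2-one; 17 tetradecanoyl chloride (myristoyl chloride)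
Product: 18 (1R,3S,6S)-1,5,5-trimethyl-6-[(1E)-3-oxobut-1-en-1-yl]-7-oxabicyclo[4.1.0]heptan-3-yl tetradecanoate
Conditions: Et3N (2 equiv), DMAP (0.1 equiv), CH2Cl2, 0 °C to rt
Reagents that add atoms: none
Why: DMAP-catalysed acylation of the unhindered secondary alcohol through the acylpyridinium ion. The C3–O bond is not broken, so the configuration is retained, and the amine takes up HCl so that the epoxide is not opened.

## Compound list

The oxygen-bearing centre C3 keeps the same spatial arrangement from 7 to 18; its descriptor (S in 7–9, R in 10–12, S from 13 on) and that of C6 (R in 13, S from 14 on) change only through changes in ligand priority.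

1 | 4,4-dimethoxybutan-2-one | CC(=O)CC(OC)OC | starting material
2 | dimethyl malonate | COC(=O)CC(=O)OC | starting material
3 | dimethyl 2-(4,4-dimethoxybutan-2-ylidene)malonate | COC(=O)C(C(=O)OC)=C(C)CC(OC)OC | intermediate
4 | dimethyl 2-(4-oxobutan-2-ylidene)malonate | COC(=O)C(C(=O)OC)=C(C)CC=O | intermediate (not isolated)
5 | methyl 4-methyl-2-oxo-2H-pyran-3-carboxylate | COC(=O)C1=C(C)C=COC1=O | intermediate
6 | 2-methylprop-1-ene (isobutylene) | CC(C)=C | starting material
7 | methyl (1S,4R)-5,8,8-trimethyl-3-oxo-2-oxabicyclo[2.2.2]oct-5-ene-4-carboxylate | O=C1O[C@H]2CC(C)(C)[C@]1(C(=O)OC)C(C)=C2 | intermediate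
8 | dimethyl (4S)-4-hydroxy-2,6,6-trimethylcyclohex-2-ene-1,1-dicarboxylate | O[C@H]1CC(C)(C)C(C(=O)OC)(C(=O)OC)C(C)=C1 | intermediate
9 | methyl (4S)-4-hydroxy-2,6,6-trimethylcyclohex-2-ene-1-carboxylate (mixture of C1 epimers) | O[C@H]1CC(C)(C)C(C(=O)OC)C(C)=C1 | intermediate
10 | methyl (4R)-4-hydroxy-2,6,6-trimethylcyclohex-1-ene-1-carboxylate | O[C@H]1CC(C)(C)C(C(=O)OC)=C(C)C1 | intermediate
11 | methyl (4R)-4-[(tert-butyldimethylsilyl)oxy]-2,6,6-trimethylcyclohex-1-ene-1-carboxylate | CC(C)(C)[Si](C)(C)O[C@H]1CC(C)(C)C(C(=O)OC)=C(C)C1 | intermediate
12 | [(4R)-4-[(tert-butyldimethylsilyl)oxy]-2,6,6-trimethylcyclohex-1-en-1-yl]methanol | CC(C)(C)[Si](C)(C)O[C@H]1CC(C)(C)C(CO)=C(C)C1 | intermediate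
13 | [(1R,4S,6R)-4-[(tert-butyldimethylsilyl)oxy]-2,2,6-trimethyl-7-oxabicyclo[4.1.0]heptan-1-yl]methanol | CC(C)(C)[Si](C)(C)O[C@H]1CC(C)(C)[C@]2(CO)O[C@]2(C)C1 | intermediate
14 | (1S,4S,6R)-4-[(tert-butyldimethylsilyl)oxy]-2,2,6-trimethyl-7-oxabicyclo[4.1.0]heptane-1-carbaldehyde | CC(C)(C)[Si](C)(C)O[C@H]1CC(C)(C)[C@]2(C=O)O[C@]2(C)C1 | intermediate
15 | (3E)-4-[(1S,4S,6R)-4-[(tert-butyldimethylsilyl)oxy]-2,2,6-trimethyl-7-oxabicyclo[4.1.0]heptan-1-yl]but-3-en-2-one | CC(C)(C)[Si](C)(C)O[C@H]1CC(C)(C)[C@]2(/C=C/C(C)=O)O[C@]2(C)C1 | intermediate
16 | (3E)-4-[(1S,4S,6R)-4-hydroxy-2,2,6-trimethyl-7-oxabicyclo[4.1.0]heptan-1-yl]but-3-en-2-one | O[C@H]1CC(C)(C)[C@]2(/C=C/C(C)=O)O[C@]2(C)C1 | intermediate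
17 | tetradecanoyl chloride (myristoyl chloride) | CCCCCCCCCCCCCC(Cl)=O | starting material
18 | (1R,3S,6S)-1,5,5-trimethyl-6-[(1E)-3-oxobut-1-en-1-yl]-7-oxabicyclo[4.1.0]heptan-3-yl tetradecanoate | CCCCCCCCCCCCCC(=O)O[C@H]1CC(C)(C)[C@]2(/C=C/C(C)=O)O[C@]2(C)C1 | target

## Step count and least certain steps

Total: 13 steps. Longest linear sequence: 13 steps (from 1 and 2 to 18; 6 and 17 enter as single reagents).

Step 3 (key step). The most likely failures are insufficient reactivity of the unactivated alkene toward the 4-methyl-substituted pyrone and erosion of the facial selectivity. The first C–C bond forms far from the ligand, and the ring must close onto the fully substituted carbon between the two carbonyl groups, so that proton loss from the cationic terminus, oligomerisation of the alkene or an unselective background reaction can compete. The fallback uses known chemistry and sets out from 5 and 6. The uncatalysed cycloaddition under high pressure (about 10–15 kbar, CH2Cl2, room temperature, no Lewis acid) should give racemic methyl 5,8,8-trimethyl-3-oxo-2-oxabicyclo[2.2.2]oct-5-ene-4-carboxylate F1. Catalytic NaOMe in MeOH opens it to racemic dimethyl 4-hydroxy-2,6,6-trimethylcyclohex-2-ene-1,1-dicarboxylate F2. Esterification with (S)-2-methoxy-2-phenylacetic acid (DCC, DMAP) gives the diastereomers dimethyl (4S)-4-{[(2S)-2-methoxy-2-phenylacetyl]oxy}-2,6,6-trimethylcyclohex-2-ene-1,1-dicarboxylate F3 and dimethyl (4R)-4-{[(2S)-2-methoxy-2-phenylacetyl]oxy}-2,6,6-trimethylcyclohex-2-ene-1,1-dicarboxylate F4, which are separated by chromatography or crystallisation. Methanolysis of F3 with NaOMe in MeOH comes back to the route at 8.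

Step 6. The most likely failure is incomplete conjugation, because the conjugated ester is twisted out of plane by its three flanking substituents and the equilibrium may be reached slowly or lie less far on the product side than wanted; vinylogous loss of the C3 oxygen from the dienolate is the second risk. The fallback moves the isomerisation to the aldehyde level, where conjugation is much easier, and sets out from 9. Silylation (TBSCl, imidazole) gives methyl (4S)-4-[(tert-butyldimethylsilyl)oxy]-2,6,6-trimethylcyclohex-2-ene-1-carboxylate F6. Reduction with iBu2AlH gives [(4S)-4-[(tert-butyldimethylsilyl)oxy]-2,6,6-trimethylcyclohex-2-en-1-yl]methanol F7. Neutral oxidation (nPr4N[RuO4], NMO) gives (4S)-4-[(tert-butyldimethylsilyl)oxy]-2,6,6-trimethylcyclohex-2-ene-1-carbaldehyde F8. Brief treatment with a weak amine base (DBU, CH2Cl2, rt) should conjugate it to (4R)-4-[(tert-butyldimethylsilyl)oxy]-2,6,6-trimethylcyclohex-1-ene-1-carbaldehyde F9. A Luche reduction (NaBH4, CeCl3, MeOH) comes back to the route at 12.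

Step 5. The most likely failure is relactonisation at 150 °C before the demethylation, since one ester group of 8 is held cis to the C3 hydroxyl; this would regenerate the bridged lactone, whose bridgehead position cannot support decarboxylation. The fallback sets out from 7 and bypasses 8. One equivalent of LiOH (THF/H2O, 0 °C) should open the strained lactone in preference to the hindered methyl ester and give, after acidification, (1S,4S)-4-hydroxy-1-(methoxycarbonyl)-2,6,6-trimethylcyclohex-2-ene-1-carboxylic acid F5. Heating F5 in toluene–pyridine at about 100 °C should bring about the classical decarboxylation of a malonic half-ester through its cyclic transition state and comes back to the route at 9.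

Step 11. The most likely failure is a sluggish olefination, because the aldehyde carbon sits on a fully substituted epoxide carbon flanked by C1 and C5 and the ketone-stabilised ylide is a weak nucleophile; prolonged heating invites rearrangement of the epoxide. The fallback replaces the phosphorus olefination by an aldol–elimination sequence and sets out from 14. Directed aldol addition of the lithium enolate of acetone (LiN(iPr)2, acetone, THF, −78 °C) to the non-enolisable aldehyde gives 4-[(1R,4S,6R)-4-[(tert-butyldimethylsilyl)oxy]-2,2,6-trimethyl-7-oxabicyclo[4.1.0]heptan-1-yl]-4-hydroxybutan-2-one F10. Mesylation (MsCl, Et3N) gives 1-[(1R,4S,6R)-4-[(tert-butyldimethylsilyl)oxy]-2,2,6-trimethyl-7-oxabicyclo[4.1.0]heptan-1-yl]-3-oxobutyl methanesulfonate F11, which eliminates with DBU in the same flask and comes back to the route at 15.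

## Further compounds

F1 | step 3 | racemic methyl 5,8,8-trimethyl-3-oxo-2-oxabicyclo[2.2.2]oct-5-ene-4-carboxylate | O=C1OC2CC(C)(C)C1(C(=O)OC)C(C)=C2
F2 | step 3 | racemic dimethyl 4-hydroxy-2,6,6-trimethylcyclohex-2-ene-1,1-dicarboxylate | OC1CC(C)(C)C(C(=O)OC)(C(=O)OC)C(C)=C1
F3 | step 3 | dimethyl (4S)-4-{[(2S)-2-methoxy-2-phenylacetyl]oxy}-2,6,6-trimethylcyclohex-2-ene-1,1-dicarboxylate | CO[C@H](C(=O)O[C@H]1CC(C)(C)C(C(=O)OC)(C(=O)OC)C(C)=C1)c1ccccc1
F4 | step 3 | dimethyl (4R)-4-{[(2S)-2-methoxy-2-phenylacetyl]oxy}-2,6,6-trimethylcyclohex-2-ene-1,1-dicarboxylate | CO[C@H](C(=O)O[C@@H]1CC(C)(C)C(C(=O)OC)(C(=O)OC)C(C)=C1)c1ccccc1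
F5 | step 5 | (1S,4S)-4-hydroxy-1-(methoxycarbonyl)-2,6,6-trimethylcyclohex-2-ene-1-carboxylic acid | O[C@H]1CC(C)(C)[C@](C(=O)O)(C(=O)OC)C(C)=C1
F6 | step 6 | methyl (4S)-4-[(tert-butyldimethylsilyl)oxy]-2,6,6-trimethylcyclohex-2-ene-1-carboxylate (C1 epimers) | CC(C)(C)[Si](C)(C)O[C@H]1CC(C)(C)C(C(=O)OC)C(C)=C1
F7 | step 6 | [(4S)-4-[(tert-butyldimethylsilyl)oxy]-2,6,6-trimethylcyclohex-2-en-1-yl]methanol (C1 epimers) | CC(C)(C)[Si](C)(C)O[C@H]1CC(C)(C)C(CO)C(C)=C1
F8 | step 6 | (4S)-4-[(tert-butyldimethylsilyl)oxy]-2,6,6-trimethylcyclohex-2-ene-1-carbaldehyde (C1 epimers) | CC(C)(C)[Si](C)(C)O[C@H]1CC(C)(C)C(C=O)C(C)=C1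
F9 | step 6 | (4R)-4-[(tert-butyldimethylsilyl)oxy]-2,6,6-trimethylcyclohex-1-ene-1-carbaldehyde | CC(C)(C)[Si](C)(C)O[C@H]1CC(C)(C)C(C=O)=C(C)C1
F10 | step 11 | 4-[(1R,4S,6R)-4-[(tert-butyldimethylsilyl)oxy]-2,2,6-trimethyl-7-oxabicyclo[4.1.0]heptan-1-yl]-4-hydroxybutan-2-one (carbinol epimers) | CC(C)(C)[Si](C)(C)O[C@H]1CC(C)(C)[C@]2(C(O)CC(C)=O)O[C@]2(C)C1
F11 | step 11 | 1-[(1R,4S,6R)-4-[(tert-butyldimethylsilyl)oxy]-2,2,6-trimethyl-7-oxabicyclo[4.1.0]heptan-1-yl]-3-oxobutyl methanesulfonate (epimers at the sulfonate-bearing carbon) | CC(C)(C)[Si](C)(C)O[C@H]1CC(C)(C)[C@]2(C(OS(C)(=O)=O)CC(C)=O)O[C@]2(C)C1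
A1 | alternative 1 | (R)-2-hydroxy-2,6,6-trimethylcyclohexane-1,4-dione | O=C1CC(C)(C)C(=O)[C@](C)(O)C1
A2 | alternative 1 | 4,4-dimethylheptane-2,3,6-trione | CC(=O)C(=O)C(C)(C)CC(C)=O
A3 | alternative 2 | tert-butyl (1S,4S,6R)-4-[(tert-butyldimethylsilyl)oxy]-2,2,6-trimethyl-7-oxabicyclo[4.1.0]heptane-1-carboxylate | CC(C)(C)[Si](C)(C)O[C@H]1CC(C)(C)[C@]2(C(=O)OC(C)(C)C)O[C@]2(C)C1
A4 | alternative 2 | tert-butyl (5S)-5-[(tert-butyldimethylsilyl)oxy]-2-chloro-3,3-dimethyl-7-oxooctanoate (C2 epimers) | CC(=O)C[C@@H](O[Si](C)(C)C(C)(C)C)CC(C)(C)C(Cl)C(=O)OC(C)(C)C
A5 | alternative 3 | 4-{[(tert-butyldimethylsilyl)oxy]methyl}-3,5,5-trimethylcyclohex-3-en-1-one | O=C1CC(C)=C(CO[Si](C)(C)C(C)(C)C)C(C)(C)C1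
A6 | alternative 3 | racemic 2-{[(tert-butyldimethylsilyl)oxy]methyl}-3,3-dimethyl-2-(prop-1-en-2-yl)cyclobutan-1-one | O=C1CC(C)(C)C1(CO[Si](C)(C)C(C)(C)C)C(C)=C
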